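(The data were computed with made-up constants, and the scatter is random.)

A small charge of solid substrate stands behind every reading here, and its balance is the way to read the ash flask: solid substrate is the limiting reagent, and in the closed flask its percentages in solid, starting material, intermediate A, intermediate B, target, decomposed reagent and side product, counted double, add up to 100.

| flask | solid substrate | temperature | remark | time |
|---|---|---|---|---|
| ash | 0.10 M | 35 °C | the very flask that is asked about, followed so far |  |
| larch | 0.067 M | 41 °C | run made earlier |  |
| flask | 0.10 M | 35 °C |  | 8.0 d |

| run | time / d | target / % |
|---|---|---|
| ash | 0.417 | 7.3 |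
| ash | 1.25 | 38.8 |
| ash | 2.50 | 44.3 |
| ash | 3.00 | 47.0 |
| ash | 5.00 | 47.3 |
| ash | 6.00 | 45.5 |
| ash | 8.00 | 46.5 |
| larch | 0.417 | 17.1 |
| larch | 0.833 | 44.2 |
| larch | 1.25 | 47.3 |
| larch | 1.67 | 47.9 |
| larch | 2.08 | 48.0 |
| larch | 2.50 | 48.3 |
| larch | 3.00 | 46.1 |

(each reading ± 1 percentage point)

- percentages count the solid substrate that a species holds: one side product counts as two
- solid, in amounts per volume of the solution: solid substrate
- target that was removed still counts
- the earlier runs were read with a standard deviation of 1 percentage point
- reactions considered so far: starting material + intermediate B -> side product; starting material -> intermediate A; solid substrate <-> starting material; intermediate B -> target; intermediate A -> decomposed reagent; intermediate A -> intermediate B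
- at the start none of the solid substrate is in solution

- north-west: at 8.0 d take out 90 % of the target then present, then wait 8.0 d
- south-east: at 8.0 d raise the temperature by 20 K, then wait 8.0 d
- north-east: change nothing and wait 8.0 d more

- target, in percent of the solid substrate first charged, at 8.0 d
- the option that brings most further target ("none" if no option brings more than 2 percentage points) (north-west / south-east / north-east / none)
- target present, with what was taken out counted in, in percent of the solid substrate first charged, after north-west
- target present, with what was taken out counted in, in percent of the solid substrate first charged, after north-east

The readings form a ladder of times. On the first rung stands the larch run, warmer and more dilute, which reads 47.3 % at 1.25 d and stays near that level. The ash flask comes next, reaching its level at 3.00 d, later than larch: it gains 31 percentage points from 0.417 d to 1.25 d, then 8.2 points up to 3.00 d. On the last rung, from 3.00 d to 8.00 d, the ash target falls by 0.5 points, less than the scatter of a reading, and no listed reaction uses target.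

On my reckoning the balance of the ash flask by 8.0 d therefore reads target plus what went to other ends, decomposed reagent and side product together. The late ash readings average 46.6 %, which leaves 53.4 % of the charge elsewhere, and their quotient is 0.872, the branch ratio, level target per unit of charge lost to other ends. The same reading for larch gives 47.6 %, about one reading's scatter higher. I would commit to 46.6 % for now and to no useful option.

The forecast says 46.8 % (45.8 % to 47.8 %), 0.20 points above my mean, with 47 % after north-west, 47 % after north-east and best none: “Heating has nothing left to convert, and waiting adds nothing”.

    starting material + intermediate B → side product (k = 0.0166 L mol⁻¹ min⁻¹, Ea = 73.0 kJ mol⁻¹)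
    starting material → intermediate A (k = 0.0639 min⁻¹, Ea = 81.0 kJ mol⁻¹)
    solid substrate ⇌ starting material, rate k3*(cs3 - [starting material]) while solid is left; crystals form when [starting material] > cs3 (solubility = 12.0 mM, k = 0.00624 min⁻¹)
    intermediate B → target (k = 0.00300 min⁻¹, Ea = 88.0 kJ mol⁻¹)
    intermediate A → decomposed reagent (k = 0.00296 min⁻¹, Ea = 92.0 kJ mol⁻¹)
    intermediate A → intermediate B (k = 0.00256 min⁻¹, Ea = 100 kJ mol⁻¹)
    (constants at 35 °C)

The ash flask gives 46.1 % at 8.0 d, and north-west, south-east and north-east each bring 0 points, so the answer is none; at that time solid substrate stands at 0 %, intermediate A at 0 % and intermediate B at 0 %. Divided by the branch ratio 0.872, itself a reading, the target of the ash flask stands for 52.9 % of the charge at other ends. A different outcome appears in the neighbouring flask kept at 60 °C, where target 52.2 % over the rest of the charge 47.8 % gives a ratio of 1.09, above 0.872, and 6.1 points more target than the ash flask, beyond the 2 points margin.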